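**Retrosynthetic overview**

- Feature: ring B is a benzene ring fused through C3a′–C7a′ to a dihydrofuran (O1′–C2′–C3′). It carries O1′ on C7a′, an OH on C4′, and C3 of the ring A dihydrobenzofuran on C6′; C5′ and C7′ are unsubstituted (primed atoms belong to the distal benzofuran).
- End game: target ⇐ cleavage of seven methyl ethers ⇐ C4′ phenol ⇐ oxidation of a C4′ pinacol boronate.
- Key disconnection: C3a′–C7a′, C6′–C7′ and C4′–C5′ by Ru-catalysed [2+2+2] of an ynol ether/alkynylboronate 1,6-diyne (tether O1′–C2′–C3′, both stereocentres preset) with the 3-ethynyl dihydrobenzofuran of ring A. Benzene ring B and its furan ring close in the same step.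
- Diyne ⇐ one-flask C-borylation and ynol ether formation ⇐ dichlorovinyl ether ⇐ anti homopropargylic alcohol ⇐ Marshall propargylation of 3,4-dimethoxybenzaldehyde with a chiral propargylic mesylate made from 3,5-dimethoxybenzaldehyde.
- Alkyne ⇐ Ohira–Bestmann ⇐ trans 3-carboxylate ⇐ oxidative ring contraction of an (R)-flavanone ⇐ asymmetric aryl addition to 7-bromo-5-methoxychromone. Ring order: pyranone, then furan of ring A, then benzene ring B together with its furan.

Key step: step 16

Remark: the ligand antipodes named in steps 1 and 10 are those expected to give the configurations drawn; if the first run shows the opposite sense, the other antipode is used and nothing else changes.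

**Route**

Step 1
Reactants: 1 3,5-dimethoxybenzaldehyde; 2 ethynyltri(propan-2-yl)silane
Product: 4 (1R)-1-(3,5-dimethoxyphenyl)-3-[tri(propan-2-yl)silyl]prop-2-yn-1-ol, via methyl(silylethynyl)zinc 3 (not isolated)
Conditions: Me2Zn (3 equiv), (S,S)-ProPhenol (10 mol %), Ph3P=O (20 mol %), toluene, 0 °C
Reagents that add atoms: none
Why: Trost ProPhenol alkynylation: the dinuclear zinc–ProPhenol complex binds the aldehyde and the alkynylzinc 3 on adjacent zinc atoms and delivers the alkynyl group to one face of the carbonyl, which sets the carbinol centre as R.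

Step 2
Reactants: 4 (1R)-propargylic alcohol
Product: 5 (1R)-1-(3,5-dimethoxyphenyl)-3-[tri(propan-2-yl)silyl]prop-2-yn-1-yl methanesulfonate
Conditions: MsCl, Et3N, CH2Cl2, −78 °C; used at once
Reagents that add atoms: methanesulfonyl chloride, CS(=O)(=O)Cl
Why: Sulfonylation of the secondary alcohol at oxygen, so the stereocentre is retained; the meta-methoxy groups do not stabilise a benzylic cation, so the mesylate should last at low temperature.

Step 3
Reactants: 5 propargylic mesylate; 6 3,4-dimethoxybenzaldehyde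
Product: 8 (1S,2S)-1-(3,4-dimethoxyphenyl)-2-(3,5-dimethoxyphenyl)-4-[tri(propan-2-yl)silyl]but-3-yn-1-ol, via allenyl(ethyl)zinc 7 (not isolated)
Conditions: Pd(OAc)2 (5 mol %), PPh3 (5 mol %), Et2Zn (3 equiv), THF, −78 → −20 °C
Reagents that add atoms: none
Why: Marshall propargylation: zerovalent palladium (formed from Pd(OAc)2, PPh3 and Et2Zn) displaces the mesylate anti by SN2′, transmetalation gives the axially chiral allenylzinc 7, and syn SE2′ addition to 6 through a chair-like six-membered transition state with the aldehyde aryl group equatorial gives the anti alcohol, so C2 is set by net inversion of the mesylate centre and C1 by the anti transition state.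

Step 4
Reactants: 8 anti homopropargylic alcohol
Product: 10 4-[(1S,2S)-1-[(E)-1,2-dichloroethenoxy]-2-(3,5-dimethoxyphenyl)-4-[tri(propan-2-yl)silyl]but-3-yn-1-yl]-1,2-dimethoxybenzene, via potassium alkoxide 9 (not isolated)
Conditions: KH (1.5 equiv), THF, 0 °C; Cl2C=CHCl (1.2 equiv), −50 → 20 °C
Reagents that add atoms: trichloroethylene, ClC=C(Cl)Cl
Why: Greene dichlorovinyl ether synthesis: the alkoxide 9 dehydrochlorinates trichloroethylene to dichloroethyne and adds to it anti, while the bulky silyl group shields the alkyne from alkoxide and the low temperature limits retro-propargylation and propargyl–allene isomerisation; no stereocentre is touched.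

Step 5
Reactants: 10 silylated dichlorovinyl ether
Product: 11 4-[(1S,2R)-1-[(E)-1,2-dichloroethenoxy]-2-(3,5-dimethoxyphenyl)but-3-yn-1-yl]-1,2-dimethoxybenzene
Conditions: TBAF·3H2O (1.2 equiv), THF, 0 °C
Reagents that add atoms: none
Why: Fluoride-induced protodesilylation of the alkynylsilane; water protonates the acetylide at once so the benzylic propargylic C–H is not isomerised, and the dichlorovinyl ether is inert to fluoride (the descriptor at C2 changes only because ethynyl ranks below aryl).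

Step 6
Reactants: 11 dichlorovinyl ether with free alkyne
Product: 15 2-[(3S,4S)-4-(3,4-dimethoxyphenyl)-3-(3,5-dimethoxyphenyl)-4-(ethynyloxy)but-1-yn-1-yl]-4,4,5,5-tetramethyl-1,3,2-dioxaborolane, via lithium acetylide 12 (not isolated), via lithium alkynylborate 13 (not isolated), via lithiated ynol ether borate 14 (not isolated)
Conditions: n-BuLi (1.0 equiv), THF, −78 °C; i-PrOBpin (1.05 equiv), −78 °C; n-BuLi (2.1 equiv), −78 → −40 °C; i-PrOH (1.1 equiv), −78 °C; Me3SiCl (2.3 equiv), −78 → 0 °C; cold filtration, used within hours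
Reagents that add atoms: 2-isopropoxy-4,4,5,5-tetramethyl-1,3,2-dioxaborolane, CC(C)OB1OC(C)(C)C(C)(C)O1
Why: Brown alkynylboronate synthesis run in one flask with the second stage of the Greene ynol ether synthesis: the sp C–H is lithiated first, the tetracoordinate borate 13 is inert to the further n-BuLi that dehydrochlorinates the vinyl ether and exchanges the second chlorine for lithium, i-PrOH protonates the alkoxyacetylide of 14 and Me3SiCl removes isopropoxide from boron as its silyl ether, so the acid-labile ynol ether never meets a protic acid; the stereocentres are not involved.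

Step 7
Reactants: 16 4-bromo-2,6-dimethoxybenzaldehyde
Product: 17 1-(4-bromo-2,6-dimethoxyphenyl)prop-2-yn-1-ol (racemic)
Conditions: HC≡CMgBr, THF, 0 °C
Reagents that add atoms: ethynylmagnesium bromide, C#C[Mg]Br
Why: Grignard addition of an acetylide to the aldehyde; the carbinol centre is formed racemic and is removed by oxidation in step 8.

Step 8
Reactants: 17 propargylic alcohol
Product: 18 1-(4-bromo-2,6-dimethoxyphenyl)prop-2-yn-1-one
Conditions: MnO2 (excess), CH2Cl2, 20 °C
Reagents that add atoms: none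
Why: MnO2 oxidation of a benzylic propargylic alcohol to the ynone, which leaves the aryl bromide and the terminal alkyne alone.

Step 9
Reactants: 18 ynone
Product: 21 7-bromo-5-methoxy-4H-chromen-4-one, via diethylamino enone 19 (not isolated), via hydroxyaryl enaminone 20 (not isolated)
Conditions: Et2NH (1.05 equiv), CH2Cl2, 20 °C; BCl3 (2.2 equiv), −78 → 0 °C; then 2 M HCl, THF, 40 °C
Reagents that add atoms: none
Why: Enaminone route to chromones: conjugate addition of the amine gives the vinylogous amide 19, whose carbonyl oxygen chelates BCl3 together with one ortho methoxy group so that only that ether is cleaved, and in aqueous acid the phenol of 20 closes the pyranone ring 6-endo by addition–elimination with loss of diethylamine.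

Step 10
Reactants: 21 chromone; 22 4-methoxyphenylboronic acid
Product: 23 (2R)-7-bromo-5-methoxy-2-(4-methoxyphenyl)-2,3-dihydro-4H-chromen-4-one
Conditions: Pd(OCOCF3)2 (5 mol %), (S)-t-BuPyOX (6 mol %), NH4PF6 (30 mol %), H2O (5 equiv), ClCH2CH2Cl, 60 °C
Reagents that add atoms: none
Why: Palladium-catalysed asymmetric conjugate addition of an arylboronic acid to a chromone (Stoltz conditions, cationic divalent palladium with a pyridine–oxazoline ligand): the ligand fixes the face of the enone that inserts into the aryl–palladium bond, which sets C2 as R, and the aryl bromide is inert to divalent palladium.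

Step 11
Reactants: 23 (R)-flavanone
Product: 24 methyl (2R,3R)-6-bromo-4-methoxy-2-(4-methoxyphenyl)-2,3-dihydro-1-benzofuran-3-carboxylate
Conditions: PhI(OAc)2 (1.2 equiv), H2SO4 (2 equiv), HC(OMe)3, 20 °C
Reagents that add atoms: trimethyl orthoformate, COC(OC)OC
Why: Oxidative ring contraction of a flavanone with a hypervalent iodine reagent in trimethyl orthoformate: the enol ether formed in situ is iodinated at C3 trans to the 2-aryl group and the ring A carbon C4a shifts from C4 to C3 antiperiplanar to the leaving iodobenzene, so C4 becomes the ester carbon, C2 keeps its configuration and the new C3 centre ends trans to the 2-aryl group.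

Step 12
Reactants: 24 trans ester
Product: 25 [(2R,3S)-6-bromo-4-methoxy-2-(4-methoxyphenyl)-2,3-dihydro-1-benzofuran-3-yl]methanol
Conditions: i-Bu2AlH (2.5 equiv), CH2Cl2, −78 → 0 °C; Rochelle salt work-up
Reagents that add atoms: none
Why: Hydride reduction of the ester to the primary alcohol with an aluminium hydride; it is done before the cross-coupling so that no C3–H α to a carbonyl meets base, which could open the furan ring by E1cB elimination of the phenoxide.

Step 13
Reactants: 25 bromo alcohol; 26 [(E)-2-(4-methoxyphenyl)ethenyl]boronic acid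
Product: 27 [(2R,3S)-4-methoxy-2-(4-methoxyphenyl)-6-[(E)-2-(4-methoxyphenyl)ethenyl]-2,3-dihydro-1-benzofuran-3-yl]methanol
Conditions: Pd(dppf)Cl2 (5 mol %), K2CO3 (3 equiv), 1,4-dioxane/H2O, 80 °C
Reagents that add atoms: none
Why: Suzuki–Miyaura coupling of the aryl bromide with an (E)-alkenylboronic acid, which keeps the alkene geometry and tolerates the free alcohol.

Step 14
Reactants: 27 styryl alcohol
Product: 28 (2R,3R)-4-methoxy-2-(4-methoxyphenyl)-6-[(E)-2-(4-methoxyphenyl)ethenyl]-2,3-dihydro-1-benzofuran-3-carbaldehyde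
Conditions: Dess–Martin periodinane (1.3 equiv), CH2Cl2, 0 → 20 °C
Reagents that add atoms: none
Why: Dess–Martin oxidation of the primary alcohol to the aldehyde under non-basic conditions, so the α-aryl aldehyde is not epimerised or ring-opened and is used at once.

Step 15
Reactants: 28 aldehyde
Product: 29 (2R,3R)-3-ethynyl-4-methoxy-2-(4-methoxyphenyl)-6-[(E)-2-(4-methoxyphenyl)ethenyl]-2,3-dihydro-1-benzofuran
Conditions: dimethyl (1-diazo-2-oxopropyl)phosphonate (1.5 equiv), K2CO3 (2 equiv), MeOH, 0 °C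
Reagents that add atoms: dimethyl (1-diazo-2-oxopropyl)phosphonate, COP(=O)(OC)C(=[N+]=[N-])C(C)=O
Why: Seyferth–Gilbert homologation in the Ohira–Bestmann variant: the diazomethylphosphonate anion made by methanolysis adds to the aldehyde and the alkylidene carbene formed after loss of phosphate and N2 gives the alkyne by 1,2-hydrogen shift; enolisation at C3 can only return the more stable trans isomer and the low temperature limits E1cB opening, so C2 and C3 are kept.

Step 16
Reactants: 29 3-ethynyl dihydrobenzofuran; 15 ynol ether–alkynylboronate diyne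
Product: 30 (2S,3S)-2-(3,4-dimethoxyphenyl)-3-(3,5-dimethoxyphenyl)-6-[(2R,3R)-4-methoxy-2-(4-methoxyphenyl)-6-[(E)-2-(4-methoxyphenyl)ethenyl]-2,3-dihydro-1-benzofuran-3-yl]-4-(4,4,5,5-tetramethyl-1,3,2-dioxaborolan-2-yl)-2,3-dihydro-1-benzofuran
Conditions: Cp*RuCl(cod) (10 mol %, divalent ruthenium), ClCH2CH2Cl, 20 °C, Ar; 15 (1.5 equiv) added over 4 h
Reagents that add atoms: none
Why: Proposed new method: the Cp*RuCl fragment left after loss of cod should bind both alkynes of 15 and couple them oxidatively to a ruthenacyclopentadiene, which forms C3a′–C7a′ and closes the dihydrofuran ring as the five-membered ring annulated through the O1′–C2′–C3′ tether; 29 then adds across the Ru–C7′ bond with its CH end on ruthenium, and reductive elimination forms C6′–C7′ and C4′–C5′ and closes benzene ring B as the [2+2+2] adduct. The closest known reactions are Cp*RuCl(cod)-catalysed cyclotrimerisations of 1,6-diynes with an alkynylboronate terminus and Rh- or Ru-catalysed [2+2+2] reactions of ynamide-tethered 1,6-diynes that give indolines; an ynol ether 1,6-diyne has not been used, but its oxygen polarises one alkyne much as nitrogen does in an ynamide. No stereocentre is formed: C2′/C3′ of 15 and C2/C3 of 29 take no part, and neither acid nor base is present to epimerise them. The step needs regioselectivity, with C3 of ring A on C6′ (meta to boron): the bulky Cp* ligand and the pinacolboryl group shield the C4′ terminus, so 29 should enter at the unsubstituted C7′ terminus with its substituent next to it, as in the meta-selective couplings of unsymmetrical diynes with terminal alkynes. It also needs cross-coupling to beat diyne dimerisation and the ynol ether to survive: slow addition keeps 15 dilute, and 20 °C avoids sigmatropic and retro-ene decomposition of the benzylic alkynyl ether.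

Step 17
Reactants: 30 C4′ boronate
Product: 31 (2S,3S)-2-(3,4-dimethoxyphenyl)-3-(3,5-dimethoxyphenyl)-6-[(2R,3R)-4-methoxy-2-(4-methoxyphenyl)-6-[(E)-2-(4-methoxyphenyl)ethenyl]-2,3-dihydro-1-benzofuran-3-yl]-2,3-dihydro-1-benzofuran-4-ol
Conditions: NaBO3·4H2O (5 equiv), THF/H2O, 20 °C
Reagents that add atoms: sodium perborate tetrahydrate, [Na+].[O-]OB=O.O.O.O.O
Why: Oxidation of an arylboronate with perborate: the peroxide adds to boron, the aryl group shifts from boron to oxygen and hydrolysis gives the phenol, while the stilbene and the aryl ethers are inert to this mild nucleophilic oxidant.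

Step 18
Reactants: 31 heptamethyl ether phenol
Product: 32 (2S,3S)-2-(3,4-dihydroxyphenyl)-3-(3,5-dihydroxyphenyl)-6-[(2R,3R)-4-hydroxy-2-(4-hydroxyphenyl)-6-[(E)-2-(4-hydroxyphenyl)ethenyl]-2,3-dihydro-1-benzofuran-3-yl]-2,3-dihydro-1-benzofuran-4-ol (CNP0107857.3)
Conditions: BBr3 (20 equiv), CH2Cl2, −78 → 0 °C; then MeOH, H2O
Reagents that add atoms: none
Why: Lewis-acid cleavage of aryl methyl ethers with BBr3 (bromide attacks the methyl group of the boron-bound ether), used in excess for seven ethers; both dihydrofurans are trans, the thermodynamic arrangement, so reversible ionisation at C2 or C2′ should not change the configuration, and C3 and C3′ are not touched.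

**Compound list**

1 | 3,5-dimethoxybenzaldehyde | COc1cc(C=O)cc(OC)c1 | starting material
2 | ethynyltri(propan-2-yl)silane | C#C[Si](C(C)C)(C(C)C)C(C)C | starting material
3 | methyl{[tri(propan-2-yl)silyl]ethynyl}zinc | C[Zn]C#C[Si](C(C)C)(C(C)C)C(C)C | intermediate (not isolated)
4 | (1R)-1-(3,5-dimethoxyphenyl)-3-[tri(propan-2-yl)silyl]prop-2-yn-1-ol | O[C@@H](C#C[Si](C(C)C)(C(C)C)C(C)C)c1cc(OC)cc(OC)c1 | intermediate
5 | (1R)-1-(3,5-dimethoxyphenyl)-3-[tri(propan-2-yl)silyl]prop-2-yn-1-yl methanesulfonate | CS(=O)(=O)O[C@@H](C#C[Si](C(C)C)(C(C)C)C(C)C)c1cc(OC)cc(OC)c1 | intermediate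
6 | 3,4-dimethoxybenzaldehyde | COc1ccc(C=O)cc1OC | starting material
7 | (Sa)-ethyl{3-(3,5-dimethoxyphenyl)-1-[tri(propan-2-yl)silyl]propa-1,2-dien-1-yl}zinc | CC[Zn]C([Si](C(C)C)(C(C)C)C(C)C)=[C@@]=C([H])c1cc(OC)cc(OC)c1 | intermediate (not isolated)
8 | (1S,2S)-1-(3,4-dimethoxyphenyl)-2-(3,5-dimethoxyphenyl)-4-[tri(propan-2-yl)silyl]but-3-yn-1-ol | O[C@H](c1ccc(OC)c(OC)c1)[C@H](C#C[Si](C(C)C)(C(C)C)C(C)C)c1cc(OC)cc(OC)c1 | intermediate
9 | potassium (1S,2S)-1-(3,4-dimethoxyphenyl)-2-(3,5-dimethoxyphenyl)-4-[tri(propan-2-yl)silyl]but-3-yn-1-olate | [K+].[O-][C@H](c1ccc(OC)c(OC)c1)[C@H](C#C[Si](C(C)C)(C(C)C)C(C)C)c1cc(OC)cc(OC)c1 | intermediate (not isolated)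
10 | 4-[(1S,2S)-1-[(E)-1,2-dichloroethenoxy]-2-(3,5-dimethoxyphenyl)-4-[tri(propan-2-yl)silyl]but-3-yn-1-yl]-1,2-dimethoxybenzene | Cl/C=C(/Cl)O[C@H](c1ccc(OC)c(OC)c1)[C@H](C#C[Si](C(C)C)(C(C)C)C(C)C)c1cc(OC)cc(OC)c1 | intermediate
11 | 4-[(1S,2R)-1-[(E)-1,2-dichloroethenoxy]-2-(3,5-dimethoxyphenyl)but-3-yn-1-yl]-1,2-dimethoxybenzene | Cl/C=C(/Cl)O[C@H](c1ccc(OC)c(OC)c1)[C@H](C#C)c1cc(OC)cc(OC)c1 | intermediate
12 | lithium acetylide of 11 | Cl/C=C(/Cl)O[C@H](c1ccc(OC)c(OC)c1)[C@H](C#C[Li])c1cc(OC)cc(OC)c1 | intermediate (not isolated)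
13 | lithium alkynyl(isopropoxy)pinacolborate carrying the dichlorovinyl ether | Cl/C=C(/Cl)O[C@H](c1ccc(OC)c(OC)c1)[C@H](C#C[B-]1(OC(C)C)OC(C)(C)C(C)(C)O1)c1cc(OC)cc(OC)c1.[Li+] | intermediate (not isolated)
14 | lithium alkynyl(isopropoxy)pinacolborate carrying the lithium alkoxyacetylide | [Li]C#CO[C@H](c1ccc(OC)c(OC)c1)[C@H](C#C[B-]1(OC(C)C)OC(C)(C)C(C)(C)O1)c1cc(OC)cc(OC)c1.[Li+] | intermediate (not isolated)
15 | 2-[(3S,4S)-4-(3,4-dimethoxyphenyl)-3-(3,5-dimethoxyphenyl)-4-(ethynyloxy)but-1-yn-1-yl]-4,4,5,5-tetramethyl-1,3,2-dioxaborolane | C#CO[C@H](c1ccc(OC)c(OC)c1)[C@H](C#CB1OC(C)(C)C(C)(C)O1)c1cc(OC)cc(OC)c1 | intermediate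
16 | 4-bromo-2,6-dimethoxybenzaldehyde | COc1cc(Br)cc(OC)c1C=O | starting material
17 | 1-(4-bromo-2,6-dimethoxyphenyl)prop-2-yn-1-ol (racemic) | COc1cc(Br)cc(OC)c1C(O)C#C | intermediate
18 | 1-(4-bromo-2,6-dimethoxyphenyl)prop-2-yn-1-one | COc1cc(Br)cc(OC)c1C(=O)C#C | intermediate
19 | (E)-1-(4-bromo-2,6-dimethoxyphenyl)-3-(diethylamino)prop-2-en-1-one | CCN(CC)/C=C/C(=O)c1c(OC)cc(Br)cc1OC | intermediate (not isolated)
20 | (E)-1-(4-bromo-2-hydroxy-6-methoxyphenyl)-3-(diethylamino)prop-2-en-1-one | CCN(CC)/C=C/C(=O)c1c(O)cc(Br)cc1OC | intermediate (not isolated)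
21 | 7-bromo-5-methoxy-4H-chromen-4-one | COc1cc(Br)cc2occc(=O)c12 | intermediate
22 | 4-methoxyphenylboronic acid | COc1ccc(B(O)O)cc1 | starting material
23 | (2R)-7-bromo-5-methoxy-2-(4-methoxyphenyl)-2,3-dihydro-4H-chromen-4-one | COc1ccc(cc1)[C@H]1CC(=O)c2c(OC)cc(Br)cc2O1 | intermediate
24 | methyl (2R,3R)-6-bromo-4-methoxy-2-(4-methoxyphenyl)-2,3-dihydro-1-benzofuran-3-carboxylate | COc1ccc(cc1)[C@@H]1Oc2cc(Br)cc(OC)c2[C@H]1C(=O)OC | intermediate
25 | [(2R,3S)-6-bromo-4-methoxy-2-(4-methoxyphenyl)-2,3-dihydro-1-benzofuran-3-yl]methanol | COc1ccc(cc1)[C@@H]1Oc2cc(Br)cc(OC)c2[C@H]1CO | intermediate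
26 | [(E)-2-(4-methoxyphenyl)ethenyl]boronic acid | COc1ccc(/C=C/B(O)O)cc1 | starting material
27 | [(2R,3S)-4-methoxy-2-(4-methoxyphenyl)-6-[(E)-2-(4-methoxyphenyl)ethenyl]-2,3-dihydro-1-benzofuran-3-yl]methanol | COc1ccc(/C=C/c2cc(OC)c3c(c2)O[C@@H](c2ccc(OC)cc2)[C@@H]3CO)cc1 | intermediate
28 | (2R,3R)-4-methoxy-2-(4-methoxyphenyl)-6-[(E)-2-(4-methoxyphenyl)ethenyl]-2,3-dihydro-1-benzofuran-3-carbaldehyde | COc1ccc(/C=C/c2cc(OC)c3c(c2)O[C@@H](c2ccc(OC)cc2)[C@@H]3C=O)cc1 | intermediate
29 | (2R,3R)-3-ethynyl-4-methoxy-2-(4-methoxyphenyl)-6-[(E)-2-(4-methoxyphenyl)ethenyl]-2,3-dihydro-1-benzofuran | COc1ccc(/C=C/c2cc(OC)c3c(c2)O[C@@H](c2ccc(OC)cc2)[C@@H]3C#C)cc1 | intermediate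
30 | bis(dihydrobenzofuran) C4′ pinacol boronate (ring A 2R,3R; ring B 2S,3S) | COc1ccc(/C=C/c2cc(OC)c3c(c2)O[C@@H](c2ccc(OC)cc2)[C@@H]3c2cc(B4OC(C)(C)C(C)(C)O4)c3c(c2)O[C@H](c2ccc(OC)c(OC)c2)[C@H]3c2cc(OC)cc(OC)c2)cc1 | intermediate
31 | bis(dihydrobenzofuran) C4′ phenol heptamethyl ether (ring A 2R,3R; ring B 2S,3S) | COc1ccc(/C=C/c2cc(OC)c3c(c2)O[C@@H](c2ccc(OC)cc2)[C@@H]3c2cc(O)c3c(c2)O[C@H](c2ccc(OC)c(OC)c2)[C@H]3c2cc(OC)cc(OC)c2)cc1 | intermediate
32 | CNP0107857.3 | Oc1ccc(/C=C/c2cc(O)c3c(c2)O[C@@H](c2ccc(O)cc2)[C@@H]3c2cc(O)c3c(c2)O[C@H](c2ccc(O)c(O)c2)[C@H]3c2cc(O)cc(O)c2)cc1 | target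

**Step count and risks**

Total: 18 steps. Longest linear sequence: 12 steps (steps 7–15, then 16–18); the diyne branch is 6 steps (1–6).

Steps most likely to fail:

1. Step 16 (key step). The ynol ether may be diverted on ruthenium (vinylidene or ketene formation), 15 may dimerise faster than it cross-couples, or 15 may rearrange before it reacts. The fallback uses known chemistry: a temporary silicon tether for the cyclotrimerisation, Tamao–Fleming and boronate oxidation, and acid-catalysed benzylic etherification. It sets out from alcohol 8 and returns at phenol 31. TBAF removes the silyl group of 8 to give (1S,2R)-1-(3,4-dimethoxyphenyl)-2-(3,5-dimethoxyphenyl)but-3-yn-1-ol F1. n-BuLi (2 equiv), i-PrOBpin and then HCl in Et2O give the alkynylboronate alcohol F2. Chloro(ethynyl)di(propan-2-yl)silane and imidazole give the ethynylsilyl ether diyne F3. Cp*RuCl(cod) couples F3 with 29, by the same regiochemical argument, to the benzo-fused oxasiline F4. H2O2, KF and KHCO3 oxidise both the C7a′–Si and the C4′–B bond of F4 to the triol F5. Catalytic camphorsulfonic acid in CH2Cl2 then ionises the 3,4-dimethoxybenzylic alcohol of F5, and either of the two equivalent phenols closes the dihydrofuran, trans under thermodynamic control, to give 31.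

2. Step 6. The second n-BuLi charge may exchange ligands at boron or deprotonate C3′, or the C–B bond may be lost on quench, so that no intact boronate diyne is obtained. The fallback carries boron through the organolithium stage as its 1,8-diaminonaphthalene amide; it sets out from 11 and returns at 31. HB(dan) with Zn(OTf)2 and pyridine in EtCN borylates the alkyne C–H of 11 to the B(dan) dichlorovinyl ether F6. n-BuLi (4.2 equiv, the first two for the N–H groups) and then MeOH give the B(dan) ynol ether diyne F7. F7 replaces 15 in step 16 and gives the aryl–B(dan) cyclotrimer F8. Aqueous H2SO4 in THF followed by NaBO3 converts F8 into 31.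

3. Step 3. Propargyl–allenyl metallotropy of the aryl-substituted allenylzinc 7 may racemise it before it adds, so that 8 forms anti but with eroded enantiomeric purity. The fallback replaces chirality transfer by resolution; it sets out from 8 and returns at 8. (S)-2-Methoxy-2-phenylacetic acid, EDC and DMAP give the (S)-O-methylmandelate of 8 F9; the diastereomers are separated by chromatography or crystallisation, and i-Bu2AlH at −78 °C cleaves the wanted ester back to 8.

**Further compounds**

F1 | step 16 | (1S,2R)-1-(3,4-dimethoxyphenyl)-2-(3,5-dimethoxyphenyl)but-3-yn-1-ol | O[C@H](c1ccc(OC)c(OC)c1)[C@H](C#C)c1cc(OC)cc(OC)c1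
F2 | step 16 | (1S,2S)-1-(3,4-dimethoxyphenyl)-2-(3,5-dimethoxyphenyl)-4-(4,4,5,5-tetramethyl-1,3,2-dioxaborolan-2-yl)but-3-yn-1-ol | O[C@H](c1ccc(OC)c(OC)c1)[C@H](C#CB1OC(C)(C)C(C)(C)O1)c1cc(OC)cc(OC)c1
F3 | step 16 | ethynyldi(propan-2-yl)silyl ether of F2 | C#C[Si](C(C)C)(C(C)C)O[C@H](c1ccc(OC)c(OC)c1)[C@H](C#CB1OC(C)(C)C(C)(C)O1)c1cc(OC)cc(OC)c1
F4 | step 16 | benzo-fused 1,2-oxasiline cyclotrimer with C4′ pinacol boronate | COc1ccc(/C=C/c2cc(OC)c3c(c2)O[C@@H](c2ccc(OC)cc2)[C@@H]3c2cc(B4OC(C)(C)C(C)(C)O4)c3c(c2)[Si](C(C)C)(C(C)C)O[C@H](c2ccc(OC)c(OC)c2)[C@H]3c2cc(OC)cc(OC)c2)cc1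
F5 | step 16 | ring-opened triol (2,6-dihydroxyaryl with free C2′ alcohol) | COc1ccc(/C=C/c2cc(OC)c3c(c2)O[C@@H](c2ccc(OC)cc2)[C@@H]3c2cc(O)c(c(O)c2)[C@@H]([C@H](O)c2ccc(OC)c(OC)c2)c2cc(OC)cc(OC)c2)cc1
F6 | step 6 | B(dan) alkynylborane carrying the (E)-1,2-dichlorovinyl ether | Cl/C=C(/Cl)O[C@H](c1ccc(OC)c(OC)c1)[C@H](C#CB1Nc2cccc3cccc(N1)c23)c1cc(OC)cc(OC)c1
F7 | step 6 | B(dan) alkynylborane carrying the terminal ynol ether | C#CO[C@H](c1ccc(OC)c(OC)c1)[C@H](C#CB1Nc2cccc3cccc(N1)c23)c1cc(OC)cc(OC)c1
F8 | step 6 | bis(dihydrobenzofuran) with B(dan) at C4′ | COc1ccc(/C=C/c2cc(OC)c3c(c2)O[C@@H](c2ccc(OC)cc2)[C@@H]3c2cc(B4Nc5cccc6cccc(N4)c56)c3c(c2)O[C@H](c2ccc(OC)c(OC)c2)[C@H]3c2cc(OC)cc(OC)c2)cc1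
F9 | step 3 | (S)-2-methoxy-2-phenylacetate of 8 | CO[C@H](C(=O)O[C@H](c1ccc(OC)c(OC)c1)[C@H](C#C[Si](C(C)C)(C(C)C)C(C)C)c1cc(OC)cc(OC)c1)c1ccccc1
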